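**Retrosynthetic overview**
1. Target ⇐ C‑2 acetoxylation of the 3‑ketone (diazo transfer, then Rh‑catalysed O–H insertion of AcOH) ⇐ Mitsunobu etherification of the C‑11 alcohol with isofraxidin.
2. trans‑Fused 4,4‑dimethyl‑3‑ketone ⇐ reductive methylation of a 4‑methyl‑4‑en‑3‑one ⇐ 1,4‑reduction of a cross‑conjugated 10‑methyl dienone.
3. Key disconnection C‑9–C‑10: that dienone (ring B, exocyclic methylene, C‑9 and quaternary C‑10) ⇐ Pd‑catalysed asymmetric dearomative para‑allylation of a 3‑substituted 2,4‑dimethylphenol carrying a vinyl epoxide.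
4. Phenol–vinyl epoxide ⇐ 2‑substituted acrolein ⇐ benzylic bromide + dilithiated methallyl alcohol; arene ⇐ 3‑methoxy‑2‑methylbenzoic acid (ortho C–H methylation, reduction, BBr3).
5. Ring order: ring A is the benzene ring of the starting acid; ring B closes in the dearomatising step; the coumarin is attached late.

Assumptions: isofraxidin and 3‑methoxy‑2‑methylbenzoic acid are bought; the ligand enantiomer in step 7 is taken to be the one that gives the (4aS,5S) series; decalin carbons carry drimane numbers C‑1 to C‑12 (C‑11 = CH2O on C‑9, C‑12 = exocyclic CH2 on C‑8).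

**Step 1**
Reactants: 1 3‑methoxy‑2‑methylbenzoic acid
Product: 2 3‑methoxy‑2,6‑dimethylbenzoic acid
Conditions: Pd(OAc)2 (10 mol %), MeB(OH)2 (2 equiv), Ag2CO3 (1 equiv), benzoquinone (0.5 equiv), K2HPO4 (1.5 equiv), t‑BuOH, 100 °C
Reagents that add atoms: methylboronic acid, CB(O)O
Why: Carboxylate‑directed ortho C–H palladation can occur only at C‑6 because the other ortho position carries the methyl group, and transmetalation from the boronic acid with reductive elimination installs the second flanking methyl group while Ag2CO3 returns zerovalent palladium to divalent palladium (directed C–H methylation).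

**Step 2**
Reactants: 2 3‑methoxy‑2,6‑dimethylbenzoic acid
Product: 3 (3‑methoxy‑2,6‑dimethylphenyl)methanol
Conditions: LiAlH4, THF, 0 °C → reflux; then H2O
Reagents that add atoms: none
Why: Hydride reduction of the hindered carboxylic acid to the benzylic alcohol, with nothing else reducible in the molecule.

**Step 3**
Reactants: 3 (3‑methoxy‑2,6‑dimethylphenyl)methanol
Product: 4 3‑(bromomethyl)‑2,4‑dimethylphenol
Conditions: BBr3 (2.5 equiv), CH2Cl2, −78 → 0 °C; then H2O
Reagents that add atoms: boron tribromide, BrB(Br)Br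
Why: BBr3 cleaves the aryl methyl ether (Lewis‑acid demethylation) and converts the electron‑rich benzylic alcohol into the bromide in the same flask, so the phenol is unmasked and C‑6 is activated at once.

**Step 4**
Reactants: 4 3‑(bromomethyl)‑2,4‑dimethylphenol, 5 2‑methylprop‑2‑en‑1‑ol (methallyl alcohol)
Product: 7 3‑[3‑(hydroxymethyl)but‑3‑en‑1‑yl]‑2,4‑dimethylphenol, via dilithiated methallyl alcohol 6 (not isolated)
Conditions: 5 (2.5 equiv), n‑BuLi (5 equiv), TMEDA, Et2O, 0 °C → rt; then 4, THF, −78 → 0 °C; then H2O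
Reagents that add atoms: none
Why: Dianion alkylation: the alkoxide‑directed allylic lithiation gives a symmetrical 2‑substituted allyl anion that displaces the benzylic bromide by SN2 (either terminus gives the same product), the first equivalent only deprotonating the phenol.

**Step 5**
Reactants: 7 3‑[3‑(hydroxymethyl)but‑3‑en‑1‑yl]‑2,4‑dimethylphenol
Product: 8 4‑(3‑hydroxy‑2,6‑dimethylphenyl)‑2‑methylidenebutanal
Conditions: MnO2 (15 equiv), CH2Cl2, rt
Reagents that add atoms: none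
Why: MnO2 oxidises only the allylic primary alcohol to the 2‑substituted acrolein (allylic oxidation) and leaves the phenol and the alkene alone.

**Step 6**
Reactants: 8 4‑(3‑hydroxy‑2,6‑dimethylphenyl)‑2‑methylidenebutanal
Product: 9 rac‑2,4‑dimethyl‑3‑[3‑(oxiran‑2‑yl)but‑3‑en‑1‑yl]phenol
Conditions: Me3S+ I− (1.5 equiv), KOt‑Bu (2.6 equiv), DMSO/THF, 0 °C → rt; then H2O
Reagents that add atoms: trimethylsulfonium iodide, C[S+](C)C.[I-]
Why: Corey–Chaykovsky methylene transfer: the sulfonium ylide adds 1,2 to the aldehyde and closes to the terminal vinyl epoxide, made as a racemate because the next step is stereoconvergent.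

**Step 7**
Reactants: 9 rac‑2,4‑dimethyl‑3‑[3‑(oxiran‑2‑yl)but‑3‑en‑1‑yl]phenol
Product: 10 (4aS,5S)‑5‑(hydroxymethyl)‑1,4a‑dimethyl‑6‑methylidene‑5,6,7,8‑tetrahydronaphthalen‑2(4aH)‑one
Conditions: Pd2(dba)3·CHCl3 (2.5 mol %), DACH‑phenyl Trost ligand (7.5 mol %) of the appropriate handedness, CH2Cl2 (0.01 M), rt
Reagents that add atoms: none
Why: Proposed new method: zerovalent palladium opens the racemic vinyl epoxide to a 2‑substituted π‑allyl complex whose alkoxide takes the phenol proton, the two allyl faces equilibrate through the σ‑bonded C‑12 terminus while the CH2O group stays syn to the C‑7 chain (dynamic kinetic asymmetric transformation), and the phenoxide para carbon C‑10 (O‑attack is geometrically excluded, only the ortho carbon C‑4 competes) adds to the substituted terminus C‑9 anti to palladium through a chair‑like transition state that puts CH2OH axial and anti to the C‑10 methyl group while the ligand selects the absolute sense; the closest known reactions are the intramolecular asymmetric allylic dearomatisation of phenols and the Trost asymmetric allylic alkylation with vinyl epoxides.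

**Step 8**
Reactants: 10 (4aS,5S)‑5‑(hydroxymethyl)‑1,4a‑dimethyl‑6‑methylidene‑5,6,7,8‑tetrahydronaphthalen‑2(4aH)‑one
Product: 12 (4aS,5S)‑5‑(hydroxymethyl)‑1,4a‑dimethyl‑6‑methylidene‑4,4a,5,6,7,8‑hexahydronaphthalen‑2(3H)‑one, via bis‑silylated dienol ether 11 (not isolated)
Conditions: Cu(OAc)2·H2O (5 mol %), 1,2‑bis(diphenylphosphino)benzene (5 mol %), PhMe2SiH (3 equiv), toluene, 0 °C → rt; then 1 M HCl, THF, 0 °C
Reagents that add atoms: none
Why: Copper hydride conjugate reduction: hydride adds only to the unsubstituted β‑carbon C‑1 of the disubstituted enone, not to the tetrasubstituted enone or the isolated exocyclic alkene, the silane traps the enolate (and silylates the hydroxyl group), and mild acid returns the enone alcohol.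

**Step 9**
Reactants: 12 (4aS,5S)‑5‑(hydroxymethyl)‑1,4a‑dimethyl‑6‑methylidene‑4,4a,5,6,7,8‑hexahydronaphthalen‑2(3H)‑one
Product: 14 (4aR,5S,8aS)‑5‑(hydroxymethyl)‑1,1,4a‑trimethyl‑6‑methylidene‑3,4,4a,5,6,7,8,8a‑octahydronaphthalen‑2(1H)‑one, via dilithium enolate alkoxide 13 (not isolated)
Conditions: Li (2.5 equiv), NH3(l)/THF, −78 °C; then MeI (5 equiv), −78 → −33 °C; then H2O
Reagents that add atoms: iodomethane, CI
Why: Stork reductive alkylation: two‑electron reduction of the enone with axial protonation at C‑5 anti to the C‑10 methyl group (the syn‑axial CH2OH can serve as the proton source) sets the trans ring fusion and gives the regiodefined C‑3/C‑4 enolate, which MeI alkylates at C‑4 to complete the gem‑dimethyl group.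

**Step 10**
Reactants: 14 (4aR,5S,8aS)‑5‑(hydroxymethyl)‑1,1,4a‑trimethyl‑6‑methylidene‑3,4,4a,5,6,7,8,8a‑octahydronaphthalen‑2(1H)‑one, 15 isofraxidin (7‑hydroxy‑6,8‑dimethoxy‑2H‑chromen‑2‑one)
Product: 16 7‑{[(1S,4aS,8aR)‑5,5,8a‑trimethyl‑2‑methylidene‑6‑oxodecahydronaphthalen‑1‑yl]methoxy}‑6,8‑dimethoxy‑2H‑chromen‑2‑one
Conditions: 15 (1.5 equiv), PPh3 (2 equiv), DIAD (2 equiv), THF, 0 → 50 °C
Reagents that add atoms: none
Why: Mitsunobu etherification: the acidic phenol displaces the oxyphosphonium derivative of the primary alcohol by SN2 at C‑11, so no stereocentre is touched.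

**Step 11**
Reactants: 16 7‑{[(1S,4aS,8aR)‑5,5,8a‑trimethyl‑2‑methylidene‑6‑oxodecahydronaphthalen‑1‑yl]methoxy}‑6,8‑dimethoxy‑2H‑chromen‑2‑one
Product: 18 7‑{[(1S,4aS,8aR)‑7‑diazo‑5,5,8a‑trimethyl‑2‑methylidene‑6‑oxodecahydronaphthalen‑1‑yl]methoxy}‑6,8‑dimethoxy‑2H‑chromen‑2‑one, via 2‑trifluoroacetyl ketone 17 (not isolated)
Conditions: LiN(SiMe3)2 (1.2 equiv), THF, −78 °C; CF3CO2CH2CF3 (1.5 equiv); then MsN3 (1.5 equiv), Et3N (1.5 equiv), H2O (1 equiv), MeCN, rt
Reagents that add atoms: methanesulfonyl azide, CS(=O)(=O)N=[N+]=[N-]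
Why: Detrifluoroacetylative diazo transfer (Regitz type): C‑2 is the only enolisable position because C‑4 is quaternary, so Claisen trifluoroacetylation followed by diazo transfer with loss of the trifluoroacetyl group gives the 2‑diazo ketone.

**Step 12**
Reactants: 18 7‑{[(1S,4aS,8aR)‑7‑diazo‑5,5,8a‑trimethyl‑2‑methylidene‑6‑oxodecahydronaphthalen‑1‑yl]methoxy}‑6,8‑dimethoxy‑2H‑chromen‑2‑one
Product: 19 (2R,4aS,8S,8aR)‑8‑{[(6,8‑dimethoxy‑2‑oxo‑2H‑chromen‑7‑yl)oxy]methyl}‑4,4,8a‑trimethyl‑7‑methylidene‑3‑oxodecahydronaphthalen‑2‑yl acetate (CNP0183157.1)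
Conditions: Rh2(OAc)4 (1 mol %), AcOH (10 equiv), CH2Cl2, 0 °C → rt
Reagents that add atoms: acetic acid, CC(=O)O
Why: Rhodium‑carbenoid O–H insertion into acetic acid gives the enol of the α‑acetoxy ketone, whose kinetic ketonisation delivers the proton to C‑2 from the face opposite the syn‑axial C‑4 and C‑10 methyl groups, so the acetoxy group ends cis to the C‑10 methyl group as in the target.

**Compound list**
1 | 3‑methoxy‑2‑methylbenzoic acid | COc1cccc(C(=O)O)c1C | starting material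
2 | 3‑methoxy‑2,6‑dimethylbenzoic acid | COc1ccc(C)c(C(=O)O)c1C | intermediate
3 | (3‑methoxy‑2,6‑dimethylphenyl)methanol | COc1ccc(C)c(CO)c1C | intermediate
4 | 3‑(bromomethyl)‑2,4‑dimethylphenol | Cc1ccc(O)c(C)c1CBr | intermediate
5 | 2‑methylprop‑2‑en‑1‑ol (methallyl alcohol) | C=C(C)CO | starting material
6 | lithium 2‑(lithiomethyl)prop‑2‑en‑1‑olate (dilithiated methallyl alcohol) | [Li]CC(=C)CO[Li] | intermediate (not isolated)
7 | 3‑[3‑(hydroxymethyl)but‑3‑en‑1‑yl]‑2,4‑dimethylphenol | C=C(CO)CCc1c(C)ccc(O)c1C | intermediate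
8 | 4‑(3‑hydroxy‑2,6‑dimethylphenyl)‑2‑methylidenebutanal | C=C(C=O)CCc1c(C)ccc(O)c1C | intermediate
9 | rac‑2,4‑dimethyl‑3‑[3‑(oxiran‑2‑yl)but‑3‑en‑1‑yl]phenol | C=C(CCc1c(C)ccc(O)c1C)C1CO1 | intermediate
10 | (4aS,5S)‑5‑(hydroxymethyl)‑1,4a‑dimethyl‑6‑methylidene‑5,6,7,8‑tetrahydronaphthalen‑2(4aH)‑one | CC1=C2CCC(=C)[C@H](CO)[C@]2(C)C=CC1=O | intermediate
11 | (4aS,5S)‑2‑[dimethyl(phenyl)silyloxy]‑5‑{[dimethyl(phenyl)silyloxy]methyl}‑1,4a‑dimethyl‑6‑methylidene‑4,4a,5,6,7,8‑hexahydronaphthalene | CC1=C2CCC(=C)[C@H](CO[Si](C)(C)c3ccccc3)[C@]2(C)CC=C1O[Si](C)(C)c1ccccc1 | intermediate (not isolated)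
12 | (4aS,5S)‑5‑(hydroxymethyl)‑1,4a‑dimethyl‑6‑methylidene‑4,4a,5,6,7,8‑hexahydronaphthalen‑2(3H)‑one | CC1=C2CCC(=C)[C@H](CO)[C@]2(C)CCC1=O | intermediate
13 | dilithium salt (C‑3 enolate, C‑11 alkoxide) of the trans‑fused 4‑methyl ketone, H‑5 anti to the C‑10 methyl | C=C1CC[C@@H]2C(C)=C(O[Li])CC[C@@]2(C)[C@H]1CO[Li] | intermediate (not isolated)
14 | (4aR,5S,8aS)‑5‑(hydroxymethyl)‑1,1,4a‑trimethyl‑6‑methylidene‑3,4,4a,5,6,7,8,8a‑octahydronaphthalen‑2(1H)‑one | C=C1CC[C@@H]2C(C)(C)C(=O)CC[C@@]2(C)[C@H]1CO | intermediate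
15 | isofraxidin (7‑hydroxy‑6,8‑dimethoxy‑2H‑chromen‑2‑one) | COc1cc2ccc(=O)oc2c(OC)c1O | starting material
16 | 7‑{[(1S,4aS,8aR)‑5,5,8a‑trimethyl‑2‑methylidene‑6‑oxodecahydronaphthalen‑1‑yl]methoxy}‑6,8‑dimethoxy‑2H‑chromen‑2‑one | C=C1CC[C@@H]2C(C)(C)C(=O)CC[C@@]2(C)[C@H]1COc1c(OC)cc2ccc(=O)oc2c1OC | intermediate
17 | 7‑{[(1S,4aS,8aR)‑5,5,8a‑trimethyl‑2‑methylidene‑6‑oxo‑7‑(trifluoroacetyl)decahydronaphthalen‑1‑yl]methoxy}‑6,8‑dimethoxy‑2H‑chromen‑2‑one (C‑2 enolised, not defined) | C=C1CC[C@@H]2C(C)(C)C(=O)C(C(=O)C(F)(F)F)C[C@@]2(C)[C@H]1COc1c(OC)cc2ccc(=O)oc2c1OC | intermediate (not isolated)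
18 | 7‑{[(1S,4aS,8aR)‑7‑diazo‑5,5,8a‑trimethyl‑2‑methylidene‑6‑oxodecahydronaphthalen‑1‑yl]methoxy}‑6,8‑dimethoxy‑2H‑chromen‑2‑one | C=C1CC[C@@H]2C(C)(C)C(=O)C(=[N+]=[N-])C[C@@]2(C)[C@H]1COc1c(OC)cc2ccc(=O)oc2c1OC | intermediate
19 | (2R,4aS,8S,8aR)‑8‑{[(6,8‑dimethoxy‑2‑oxo‑2H‑chromen‑7‑yl)oxy]methyl}‑4,4,8a‑trimethyl‑7‑methylidene‑3‑oxodecahydronaphthalen‑2‑yl acetate | C=C1CC[C@@H]2C(C)(C)C(=O)[C@H](OC(C)=O)C[C@@]2(C)[C@H]1COc1c(OC)cc2ccc(=O)oc2c1OC | target

**Totals**
Total step count: 12. Longest linear sequence: 12 steps (1 → 19); 5 and 15 enter as bought materials.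

**Three steps most likely to fail, with fallbacks**

Step 7 (key step). The ortho carbon C‑4 can compete with C‑10, the anti π‑allyl isomer or a boat closure would give the C‑9 epimer, and the enantioselectivity is untested. The fallback sets out from 9 and comes back at 10, carrying the stereochemistry in the substrate instead of the catalyst. The phenol is silylated (TBSCl, imidazole) to the racemic silyl ether F1. Hydrolytic kinetic resolution with (salen)Co(OAc) (the enantiomer of the catalyst that leaves the (S)‑epoxide) and 0.55 equiv of H2O gives the (S)‑epoxide silyl ether F2. Bu4NF in THF, followed by dilution with (CF3)2CHOH, frees the phenoxide, whose para carbon opens the allylic epoxide carbon by a metal‑free SN2 reaction with inversion. C‑9 is then fixed by F2 and C‑10 by the same chair‑like closure. The C‑4/C‑10 site‑selectivity risk is not removed by this fallback.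

Step 10. The CH2OH group is axial and next to the quaternary C‑10, and isofraxidin is a 2,6‑disubstituted phenol, so the Mitsunobu reaction may stall. The fallback sets out from 14 and comes back at 16. Tf2O and 2,6‑lutidine at −78 °C give the primary triflate F3, which the caesium salt of 15 (Cs2CO3, DMF, rt) displaces in a plain SN2 reaction.

Step 12. Ketonisation of the enol may not be face‑selective enough, and a 1,2‑hydride shift of the carbenoid would give the 1‑en‑3‑one. The fallback sets out from 16 and comes back at 19, bypassing 17 and 18. LiN(SiMe3)2 and then 3‑phenyl‑2‑(phenylsulfonyl)oxaziridine hydroxylate the enolate on its open face to give the 2‑hydroxy ketone F4 (OH trans to the C‑10 methyl group). Mitsunobu esterification with AcOH, PPh3 and DIAD then inverts C‑2 to give the acetate.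

**Further compounds**
F1 | step 7 | rac‑tert‑butyl{2,4‑dimethyl‑3‑[3‑(oxiran‑2‑yl)but‑3‑en‑1‑yl]phenoxy}dimethylsilane | C=C(CCc1c(C)ccc(O[Si](C)(C)C(C)(C)C)c1C)C1CO1
F2 | step 7 | tert‑butyl(2,4‑dimethyl‑3‑{3‑[(2S)‑oxiran‑2‑yl]but‑3‑en‑1‑yl}phenoxy)dimethylsilane | C=C(CCc1c(C)ccc(O[Si](C)(C)C(C)(C)C)c1C)[C@H]1CO1
F3 | step 10 | [(1S,4aS,8aR)‑5,5,8a‑trimethyl‑2‑methylidene‑6‑oxodecahydronaphthalen‑1‑yl]methyl trifluoromethanesulfonate | C=C1CC[C@@H]2C(C)(C)C(=O)CC[C@@]2(C)[C@H]1COS(=O)(=O)C(F)(F)F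
F4 | step 12 | 7‑{[(1S,4aS,7S,8aR)‑7‑hydroxy‑5,5,8a‑trimethyl‑2‑methylidene‑6‑oxodecahydronaphthalen‑1‑yl]methoxy}‑6,8‑dimethoxy‑2H‑chromen‑2‑one | C=C1CC[C@@H]2C(C)(C)C(=O)[C@@H](O)C[C@@]2(C)[C@H]1COc1c(OC)cc2ccc(=O)oc2c1OC
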